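**Retrosynthetic overview**
- The target is unmasked last from a bicyclic 3-acyl-4-(methylsulfanyl)enedione (hydrolysis of the thioenol ether, loss of a silyl ether).
- The six-membered ring is the last ring formed: an intramolecular Michael addition–elimination of the cyclopentanone enolate (methyl-bearing α-carbon) onto a tethered acyl ketene dithioacetal sets the second quaternary bridgehead.
- The cyclisation precursor comes from an aldol union (then oxidation) at the prenyl-bearing α-carbon of a 2,3,5-trisubstituted cyclopentanone with 2-[bis(methylsulfanyl)methylidene]-4-methyl-3-oxopentanal, which carries the three bridge carbons and the isobutyryl group.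
- The cyclopentanone fragment (five-membered ring bought as 2-methylcyclopent-2-en-1-one) is made by rhodium-catalysed asymmetric isopropenyl addition (sole source of absolute configuration), alkene hydration and prenylation; prenyl bromide comes from 2-methylbut-3-en-2-ol.
- The aldehyde fragment comes from 3-methylbutan-2-one by formylation, then CS2/MeI.

Assumption: the target is the (1R,5R,6R) enol-triketone of the given SMILES; its enol tautomers interconvert, so either enol form is the target.
Locants C2, C3 and C5 in the explanations are those of the cyclopentanone (C1 carbonyl, C2 methyl-bearing, C3 side-chain-bearing, C5 prenyl-bearing carbon).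

**Step 1**
Reactants: 1 2-methylcyclopent-2-en-1-one; 2 potassium trifluoro(prop-1-en-2-yl)borate
Product: 4 (2S,3R)-2-methyl-3-(prop-1-en-2-yl)cyclopentan-1-one, via C2-epimer mixture 3 (not isolated)
Conditions: [Rh(cod)2]BF4 (3 mol %), (R)-BINAP (3.3 mol %), toluene/H2O (10:1), 100 °C; then DBU (0.2 equiv), CH2Cl2, 23 °C
Reagents that add atoms: none
Why: Hayashi–Miyaura rhodium-catalysed asymmetric 1,4-addition, in which the (R)-BINAP–rhodium isopropenyl species adds to one enantioface of the enone and sets C3 as R, and protonation followed by DBU equilibration puts the C2 methyl trans to it (2S).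

**Step 2**
Reactants: 4 (2S,3R)-2-methyl-3-(prop-1-en-2-yl)cyclopentan-1-one
Product: 5 (2S,3R)-3-(2-hydroxypropan-2-yl)-2-methylcyclopentan-1-one
Conditions: Co(acac)2 (0.2 equiv), PhSiH3 (2.2 equiv), O2 (1 atm), THF, 23 °C
Reagents that add atoms: dioxygen, O=O
Why: Mukaiyama hydration (cobalt hydride hydrogen-atom transfer to the 1,1-disubstituted alkene, O2 capture of the tertiary radical, reduction of the peroxide) gives the Markovnikov tertiary alcohol and leaves the ketone and both stereocentres untouched.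

**Step 3**
Reactants: 6 2-methylbut-3-en-2-ol
Product: 7 1-bromo-3-methylbut-2-ene (prenyl bromide)
Conditions: 48 % aq HBr, 0 °C
Reagents that add atoms: hydrogen bromide, Br
Why: Acid-promoted allylic substitution with transposition (SN1/SN2′) turns the tertiary allylic alcohol into the more stable primary allylic bromide.

**Step 4**
Reactants: 5 (2S,3R)-3-(2-hydroxypropan-2-yl)-2-methylcyclopentan-1-one; 7 1-bromo-3-methylbut-2-ene
Product: 9 (2S,3R)-2-methyl-5-(3-methylbut-2-en-1-yl)-3-{2-[(trimethylsilyl)oxy]propan-2-yl}cyclopentan-1-one (C5 epimers), via lithium alkoxide 8 (not isolated)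
Conditions: LiN(i-Pr)2 (2.2 equiv), THF, −78 °C; 7 (1.1 equiv), DMPU, −78 → −30 °C; then Me3SiCl (1.5 equiv), −30 → 0 °C
Reagents that add atoms: chlorotrimethylsilane, C[Si](C)(C)Cl
Why: Kinetic enolate alkylation, in which the second equivalent of LiN(i-Pr)2 deprotonates the unhindered CH2 (C5), prenyl bromide alkylates that enolate and Me3SiCl caps the lithium alkoxide, the new C5 centre being an epimer mixture that is erased when C5 is enolised in step 7.

**Step 5**
Reactants: 10 3-methylbutan-2-one
Product: 11 sodium (1Z)-4-methyl-3-oxopent-1-en-1-olate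
Conditions: HCO2Et (1.2 equiv), NaOEt (1.05 equiv), Et2O, 0 → 23 °C
Reagents that add atoms: ethyl formate, CCOC=O; sodium ethoxide, [Na+].[O-]CC
Why: Crossed Claisen condensation (formylation) at the methyl group of the ketone, pulled forward by formation of the sodium enolate of the β-keto aldehyde.

**Step 6**
Reactants: 11 sodium (1Z)-4-methyl-3-oxopent-1-en-1-olate
Product: 12 2-[bis(methylsulfanyl)methylidene]-4-methyl-3-oxopentanal
Conditions: NaH (1.05 equiv), CS2 (1.1 equiv), DMF, 0 °C; then MeI (2.2 equiv), 0 → 23 °C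
Reagents that add atoms: carbon disulfide, S=C=S; iodomethane, CI
Why: The doubly activated carbon is deprotonated and adds to CS2, and the dithiolate is methylated twice on sulfur (ketene dithioacetal synthesis).

**Step 7**
Reactants: 9 (2S,3R)-2-methyl-5-(3-methylbut-2-en-1-yl)-3-{2-[(trimethylsilyl)oxy]propan-2-yl}cyclopentan-1-one (C5 epimers); 12 2-[bis(methylsulfanyl)methylidene]-4-methyl-3-oxopentanal
Product: 13 (2S,3R,5S)-5-{2-[bis(methylsulfanyl)methylidene]-1-hydroxy-4-methyl-3-oxopentyl}-2-methyl-5-(3-methylbut-2-en-1-yl)-3-{2-[(trimethylsilyl)oxy]propan-2-yl}cyclopentan-1-one (carbinol epimers)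
Conditions: LiN(i-Pr)2 (1.1 equiv), THF, −78 °C; 12 (1.2 equiv), −78 °C; AcOH, −78 °C
Reagents that add atoms: none
Why: Aldol addition of a kinetic lithium enolate, in which the base takes the C5 proton rather than the C2 proton shielded by the neighbouring CMe2OSiMe3 group and the aldehyde of 12 adds to the enolate face opposite that group, creating the quaternary centre C5 with the new chain trans to the C3 substituent.

**Step 8**
Reactants: 13 the aldol adduct of step 7
Product: 14 (2S,3R,5R)-5-{2-[bis(methylsulfanyl)methylidene]-4-methyl-3-oxopentanoyl}-2-methyl-5-(3-methylbut-2-en-1-yl)-3-{2-[(trimethylsilyl)oxy]propan-2-yl}cyclopentan-1-one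
Conditions: Dess–Martin periodinane (1.5 equiv), pyridine, CH2Cl2, 0 → 23 °C
Reagents that add atoms: none
Why: Dess–Martin oxidation of the secondary alcohol gives the non-enolisable β-diketone, which shuts off retro-aldol cleavage and makes the ketene dithioacetal a doubly activated Michael acceptor.

**Step 9**
Reactants: 14 the β-diketone of step 8
Product: 16 (1R,5R,6R)-4-hydroxy-6-(2-hydroxypropan-2-yl)-5-methyl-1-(3-methylbut-2-en-1-yl)-3-(2-methylpropanoyl)bicyclo[3.2.1]oct-3-ene-2,8-dione, via bicyclic thioenol ether 15 (not isolated)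
Conditions: KN(SiMe3)2 (1.2 equiv), THF, −78 → 0 °C; then LiOH (3 equiv), THF/H2O, 23 °C; then 1 M HCl, 23 °C
Reagents that add atoms: lithium hydroxide, [Li+].[OH-]
Why: Intramolecular Michael addition–elimination, in which the enolate formed at C2 (the only α-proton left) attacks the bis(methylsulfanyl) carbon from the face dictated by the tether at C5, expels thiolate and so closes the six-membered ring and sets the second quaternary bridgehead with the methyl group cis to the C3 side chain, after which hydroxide replaces the remaining methylsulfanyl group by addition–elimination and acid cleaves the silyl ether.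

**Compound list**
1 | 2-methylcyclopent-2-en-1-one | CC1=CCCC1=O | starting material
2 | potassium trifluoro(prop-1-en-2-yl)borate | [K+].C=C(C)[B-](F)(F)F | starting material
3 | (3R)-2-methyl-3-(prop-1-en-2-yl)cyclopentan-1-one (C2 epimers) | O=C1C(C)[C@H](C(C)=C)CC1 | intermediate
4 | (2S,3R)-2-methyl-3-(prop-1-en-2-yl)cyclopentan-1-one | O=C1[C@@H](C)[C@H](C(C)=C)CC1 | intermediate
5 | (2S,3R)-3-(2-hydroxypropan-2-yl)-2-methylcyclopentan-1-one | O=C1[C@@H](C)[C@H](C(C)(C)O)CC1 | intermediate
6 | 2-methylbut-3-en-2-ol | CC(C)(O)C=C | starting material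
7 | 1-bromo-3-methylbut-2-ene | CC(C)=CCBr | intermediate
8 | lithium 2-[(1R,2S)-2-methyl-4-(3-methylbut-2-en-1-yl)-3-oxocyclopentyl]propan-2-olate (C4 epimers) | O=C1[C@@H](C)[C@H](C(C)(C)[O-])CC1CC=C(C)C.[Li+] | intermediate
9 | (2S,3R)-2-methyl-5-(3-methylbut-2-en-1-yl)-3-{2-[(trimethylsilyl)oxy]propan-2-yl}cyclopentan-1-one (C5 epimers) | O=C1[C@@H](C)[C@H](C(C)(C)O[Si](C)(C)C)CC1CC=C(C)C | intermediate
10 | 3-methylbutan-2-one | CC(=O)C(C)C | starting material
11 | sodium (1Z)-4-methyl-3-oxopent-1-en-1-olate | [Na+].[O-]/C=C\C(=O)C(C)C | intermediate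
12 | 2-[bis(methylsulfanyl)methylidene]-4-methyl-3-oxopentanal | CSC(SC)=C(C=O)C(=O)C(C)C | intermediate
13 | (2S,3R,5S)-5-{2-[bis(methylsulfanyl)methylidene]-1-hydroxy-4-methyl-3-oxopentyl}-2-methyl-5-(3-methylbut-2-en-1-yl)-3-{2-[(trimethylsilyl)oxy]propan-2-yl}cyclopentan-1-one (carbinol epimers) | O=C1[C@@H](C)[C@H](C(C)(C)O[Si](C)(C)C)C[C@@]1(CC=C(C)C)C(O)C(=C(SC)SC)C(=O)C(C)C | intermediate
14 | (2S,3R,5R)-5-{2-[bis(methylsulfanyl)methylidene]-4-methyl-3-oxopentanoyl}-2-methyl-5-(3-methylbut-2-en-1-yl)-3-{2-[(trimethylsilyl)oxy]propan-2-yl}cyclopentan-1-one | O=C1[C@@H](C)[C@H](C(C)(C)O[Si](C)(C)C)C[C@@]1(CC=C(C)C)C(=O)C(=C(SC)SC)C(=O)C(C)C | intermediate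
15 | (1R,5S,6R)-5-methyl-1-(3-methylbut-2-en-1-yl)-3-(2-methylpropanoyl)-4-(methylsulfanyl)-6-{2-[(trimethylsilyl)oxy]propan-2-yl}bicyclo[3.2.1]oct-3-ene-2,8-dione | CC(C)=CC[C@@]12C[C@@H](C(C)(C)O[Si](C)(C)C)[C@@](C)(C1=O)C(SC)=C(C(=O)C(C)C)C2=O | intermediate
16 | (1R,5R,6R)-4-hydroxy-6-(2-hydroxypropan-2-yl)-5-methyl-1-(3-methylbut-2-en-1-yl)-3-(2-methylpropanoyl)bicyclo[3.2.1]oct-3-ene-2,8-dione | CC(C)=CC[C@@]12C[C@@H](C(C)(C)O)[C@@](C)(C1=O)C(O)=C(C(=O)C(C)C)C2=O | target

**Step count and risks**
Total step count: 9. Longest linear sequence: 6 steps (1 → 2 → 4 → 7 → 8 → 9). Step 3 and steps 5–6 are side branches that join at steps 4 and 7.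

The three steps most likely to fail:

Step 1 is at risk because an α-methyl enone inserts slowly into the rhodium–alkenyl bond, so conversion and ee may suffer. The fallback leaves the boron/rhodium/protonation manifold and sets out again from 1 with a copper-catalysed asymmetric Grignard addition and enolate trapping. Isopropenylmagnesium bromide, Cu(OTf)2 and a chiral N-heterocyclic carbene ligand (imidazolinium precursor, the enantiomer that gives the 3R ketone) in Et2O at −30 °C, then Me3SiCl/Et3N, give the enol silane (3S)-trimethyl{[2-methyl-3-(prop-1-en-2-yl)cyclopent-1-en-1-yl]oxy}silane F1. Protonolysis (AcOH, MeOH/THF, then DBU) returns to 4.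

Step 7 is at risk because a hindered tetrasubstituted enolate must form a quaternary centre. The aldolate can revert, and selectivity for the face opposite the C3 side chain may be only moderate. Deprotonation at C2 instead of C5 is not fatal, since that regioisomeric adduct converges on 16 through steps 8 and 9. The fallback swaps the roles of the two electrophilic carbons of 12; it sets out from 9 and 12 and comes back at 16. The potassium enolate of 9 (KH, THF, 0 → 23 °C, where aldol adducts revert) attacks the bis(methylsulfanyl) carbon of 12 and expels thiolate (intermolecular Michael addition–elimination). This gives the enal (2S,3R,5R)-5-[2-formyl-4-methyl-1-(methylsulfanyl)-3-oxopent-1-en-1-yl]-2-methyl-5-(3-methylbut-2-en-1-yl)-3-{2-[(trimethylsilyl)oxy]propan-2-yl}cyclopentan-1-one F2. KN(SiMe3)2 (THF, −78 °C) then closes the ring by intramolecular aldol of the C2 enolate onto the aldehyde to give the ketol (1R,5R,7R)-2-hydroxy-1-methyl-5-(3-methylbut-2-en-1-yl)-3-(2-methylpropanoyl)-4-(methylsulfanyl)-7-{2-[(trimethylsilyl)oxy]propan-2-yl}bicyclo[3.2.1]oct-3-en-8-one F3. Dess–Martin oxidation gives the regioisomeric thioenol ether (1S,5R,7R)-1-methyl-5-(3-methylbut-2-en-1-yl)-3-(2-methylpropanoyl)-4-(methylsulfanyl)-7-{2-[(trimethylsilyl)oxy]propan-2-yl}bicyclo[3.2.1]oct-3-ene-2,8-dione F4. LiOH and then HCl, as in step 9, deliver 16.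

Step 9 is at risk because the ambident enolate may attack the ketene dithioacetal through oxygen (giving a fused enol ether) instead of carbon, and the C–C bond forms a congested quaternary centre. The fallback sets out from 14 and blocks the enolate oxygen. Me3SiOTf/Et3N (CH2Cl2, 0 °C) gives the enol silane 2-[bis(methylsulfanyl)methylidene]-4-methyl-1-[(1R,4R)-3-methyl-1-(3-methylbut-2-en-1-yl)-2-[(trimethylsilyl)oxy]-4-{2-[(trimethylsilyl)oxy]propan-2-yl}cyclopent-2-en-1-yl]pentane-1,3-dione F5. Lewis acid activation of the acceptor (SnCl4, CH2Cl2, −78 °C; Mukaiyama–Michael addition–elimination with loss of the silyl and one methylsulfanyl group) then cyclises it through carbon only. This returns to 15, which LiOH and then HCl convert to 16.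

**Further compounds**
F1 | step 1 | (3S)-trimethyl{[2-methyl-3-(prop-1-en-2-yl)cyclopent-1-en-1-yl]oxy}silane | C=C(C)[C@@H]1CCC(O[Si](C)(C)C)=C1C
F2 | step 7 | (2S,3R,5R)-5-[2-formyl-4-methyl-1-(methylsulfanyl)-3-oxopent-1-en-1-yl]-2-methyl-5-(3-methylbut-2-en-1-yl)-3-{2-[(trimethylsilyl)oxy]propan-2-yl}cyclopentan-1-one | O=C1[C@@H](C)[C@H](C(C)(C)O[Si](C)(C)C)C[C@@]1(CC=C(C)C)C(SC)=C(C=O)C(=O)C(C)C
F3 | step 7 | (1R,5R,7R)-2-hydroxy-1-methyl-5-(3-methylbut-2-en-1-yl)-3-(2-methylpropanoyl)-4-(methylsulfanyl)-7-{2-[(trimethylsilyl)oxy]propan-2-yl}bicyclo[3.2.1]oct-3-en-8-one (carbinol epimers) | CC(C)=CC[C@@]12C[C@@H](C(C)(C)O[Si](C)(C)C)[C@@](C)(C1=O)C(O)C(C(=O)C(C)C)=C2SC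
F4 | step 7 | (1S,5R,7R)-1-methyl-5-(3-methylbut-2-en-1-yl)-3-(2-methylpropanoyl)-4-(methylsulfanyl)-7-{2-[(trimethylsilyl)oxy]propan-2-yl}bicyclo[3.2.1]oct-3-ene-2,8-dione | CC(C)=CC[C@@]12C[C@@H](C(C)(C)O[Si](C)(C)C)[C@@](C)(C1=O)C(=O)C(C(=O)C(C)C)=C2SC
F5 | step 9 | 2-[bis(methylsulfanyl)methylidene]-4-methyl-1-[(1R,4R)-3-methyl-1-(3-methylbut-2-en-1-yl)-2-[(trimethylsilyl)oxy]-4-{2-[(trimethylsilyl)oxy]propan-2-yl}cyclopent-2-en-1-yl]pentane-1,3-dione | C[Si](C)(C)OC1=C(C)[C@H](C(C)(C)O[Si](C)(C)C)C[C@@]1(CC=C(C)C)C(=O)C(=C(SC)SC)C(=O)C(C)C
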